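**Retrosynthetic overview**

1. Target 17 comes from 16 by hydrogenolysis of two benzyl ethers; 16 from diol glycal 15 by hydroxyl-directed hydrogenation of C1=C2, which sets C1; 15 from bis-silyl glycal 14.
2. Feature used: in the oxane ring (O1, C1 to C5) the oxygen O1 links the guaiacyl-bearing C1 to C5, so O1, C1 and the aryl group enter as one unit, the 4-benzyloxy-3-methoxybenzoate of the C5 hydroxyl, and only C1–C2 remains to be made.
3. 14 comes from ester 12 by carbonyl–olefin ring-closing metathesis with a reduced titanium ethylidene: C1=C2 is formed and the oxane ring, the only ring built, is closed last.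
4. 12 comes from 11 (C3 silylation), 11 from β-hydroxy enone 8 and aldehyde 9 (Evans–Tishchenko: sets C3, places the ester on O5), 8 from aldehyde 6 and diene 7 (Felkin Mukaiyama aldol: C4–C5 bond, sets C5).
5. 6 comes from D-tyrosine 1 in four steps; C6 is carried over by retentive diazotisation.

Key step: step 8

Remark: chain carbons are numbered C1 (guaiacyl-bearing) to C7 with the ring oxygen O1 between C1 and C5; aldehyde 9 and diene 7 are taken as purchased materials.

**Route**

Step 1
Reactants: 1 D-tyrosine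
Product: 3 (R)-2-hydroxy-3-(4-hydroxyphenyl)propanoic acid, via α-lactone 2 (not isolated)
Conditions: NaNO2, 1 M H2SO4, H2O, 0 °C → rt
Reagents that add atoms: water, O
Why: Diazotisation of the α-amino acid should proceed with net retention, because the carboxylate displaces N2 with inversion to give α-lactone 2 and water opens it with a second inversion, so C6 keeps the R configuration of D-tyrosine.

Step 2
Reactants: 3 (R)-2-hydroxy-3-(4-hydroxyphenyl)propanoic acid
Product: 4 benzyl (R)-3-(4-benzyloxyphenyl)-2-hydroxypropanoate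
Conditions: BnBr (2.2 equiv), K2CO3, DMF, rt
Reagents that add atoms: benzyl bromide, BrCc1ccccc1
Why: Williamson-type O-alkylation in which K2CO3 deprotonates only the carboxylic acid and the phenol, so both are benzylated while the secondary alcohol stays free and the stereocentre is untouched.

Step 3
Reactants: 4 benzyl (R)-3-(4-benzyloxyphenyl)-2-hydroxypropanoate
Product: 5 benzyl (R)-3-(4-benzyloxyphenyl)-2-(tert-butyldimethylsilyloxy)propanoate
Conditions: TBSCl, imidazole, DMF, rt
Reagents that add atoms: tert-butyldimethylsilyl chloride, CC(C)(C)[Si](C)(C)Cl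
Why: Standard imidazole-mediated silylation of the secondary alcohol, giving a bulky silyl ether that later excludes chelation in the aldol step.

Step 4
Reactants: 5 benzyl (R)-3-(4-benzyloxyphenyl)-2-(tert-butyldimethylsilyloxy)propanoate
Product: 6 (R)-3-(4-benzyloxyphenyl)-2-(tert-butyldimethylsilyloxy)propanal
Conditions: iBu2AlH (1.1 equiv), CH2Cl2, −78 °C; aq. potassium sodium tartrate
Reagents that add atoms: none
Why: Partial reduction of an α-silyloxy ester with iBu2AlH at −78 °C should stop at the aldehyde oxidation level because the first hydride adduct does not collapse before work-up, and the aldehyde is used at once to avoid epimerisation at C6.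

Step 5
Reactants: 6 (R)-3-(4-benzyloxyphenyl)-2-(tert-butyldimethylsilyloxy)propanal; 7 2-(trimethylsilyloxy)buta-1,3-diene
Product: 8 (5S,6R)-7-(4-benzyloxyphenyl)-6-(tert-butyldimethylsilyloxy)-5-hydroxyhept-1-en-3-one
Conditions: BF3·OEt2, CH2Cl2, −78 °C; aq. NaHCO3
Reagents that add atoms: none
Why: Mukaiyama aldol addition of the enol silane carbon of 7 to the BF3-activated aldehyde, in which monodentate BF3 and the bulky silyl ether exclude chelation, so attack anti to the C6–O bond (polar Felkin–Anh) should set C5 as S, anti to the C6 oxygen; any 5,6-syn isomer should be separable here.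

Step 6
Reactants: 8 (5S,6R)-7-(4-benzyloxyphenyl)-6-(tert-butyldimethylsilyloxy)-5-hydroxyhept-1-en-3-one; 9 4-benzyloxy-3-methoxybenzaldehyde
Product: 11 (3S,5S,6R)-7-(4-benzyloxyphenyl)-6-(tert-butyldimethylsilyloxy)-3-hydroxyhept-1-en-5-yl 4-benzyloxy-3-methoxybenzoate, via samarium hemiacetal 10 (not isolated)
Conditions: SmI2 (0.3 equiv), 9 (4 equiv), THF, −10 °C, dark
Reagents that add atoms: none
Why: Evans–Tishchenko reduction, in which the C5 hydroxyl adds to aldehyde 9 and, in hemiacetal 10 held on trivalent samarium, the hemiacetal C–H is transferred to the C3 ketone through a chair-like six-membered transition state, which should set C3 as S (1,3-anti to C5) and leave the aryl ester on O5.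

Step 7
Reactants: 11 (3S,5S,6R)-7-(4-benzyloxyphenyl)-6-(tert-butyldimethylsilyloxy)-3-hydroxyhept-1-en-5-yl 4-benzyloxy-3-methoxybenzoate
Product: 12 (3S,5S,6R)-7-(4-benzyloxyphenyl)-3,6-bis(tert-butyldimethylsilyloxy)hept-1-en-5-yl 4-benzyloxy-3-methoxybenzoate
Conditions: TBSOTf, 2,6-lutidine, CH2Cl2, −78 °C
Reagents that add atoms: tert-butyldimethylsilyl trifluoromethanesulfonate, CC(C)(C)[Si](C)(C)OS(=O)(=O)C(F)(F)F
Why: Silylation of the allylic C3 hydroxyl with a silyl triflate and a hindered pyridine base is fast at low temperature and should leave no time for 1,3-migration of the aryl ester from O5 to O3.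

Step 8
Reactants: 12 (3S,5S,6R)-7-(4-benzyloxyphenyl)-3,6-bis(tert-butyldimethylsilyloxy)hept-1-en-5-yl 4-benzyloxy-3-methoxybenzoate
Product: 14 (2S,4S)-6-(4-benzyloxy-3-methoxyphenyl)-2-[(1R)-2-(4-benzyloxyphenyl)-1-(tert-butyldimethylsilyloxy)ethyl]-4-(tert-butyldimethylsilyloxy)-3,4-dihydro-2H-pyran, via titanium alkylidene 13 (not isolated)
Conditions: TiCl4, TMEDA, Zn, PbCl2 (cat.), CH3CHBr2, THF–CH2Cl2, 0 → 65 °C; aq. K2CO3, Et3N-buffered SiO2
Reagents that add atoms: none
Why: This is an olefinic ester cyclisation with the Takai–Utimoto reduced titanium ethylidene, a carbonyl–olefin ring-closing metathesis whose closest known type is the reductive cyclisation of olefinic esters to cyclic enol ethers; the ethylidene first exchanges with the monosubstituted vinyl group by [2+2] cycloaddition and cycloreversion, releasing propene and placing titanium on C2 in alkylidene 13. Alkylidene 13 then adds across the ester carbonyl to an oxatitanacyclobutane, whose cycloreversion forms C1=C2 and leaves the carbonyl oxygen on titanium. The oxane ring (O1, C1 to C5) is thereby closed by intramolecular carbonyl olefination as a six-membered ring with an endocyclic enol ether double bond. No stereocentre is formed, and C3, C5 and C6 are not at risk because the aryl ester has no α-hydrogen and the medium is neither protic nor strongly basic. The step needs ring closure to win over plain ethylidenation of the ester, which the substrate secures through its unhindered terminal alkene as initiation site, its hindered and electron-rich (poorly electrophilic) benzoate carbonyl, and the six-membered ring size; the ethylidene reagent, less prone than a methylidene to olefinate the ester directly, supports this. The product is an acid-labile 2-aryl glycal and is therefore handled only under basic conditions.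

Step 9
Reactants: 14 (2S,4S)-6-(4-benzyloxy-3-methoxyphenyl)-2-[(1R)-2-(4-benzyloxyphenyl)-1-(tert-butyldimethylsilyloxy)ethyl]-4-(tert-butyldimethylsilyloxy)-3,4-dihydro-2H-pyran
Product: 15 (2S,4S)-6-(4-benzyloxy-3-methoxyphenyl)-2-[(1R)-2-(4-benzyloxyphenyl)-1-hydroxyethyl]-3,4-dihydro-2H-pyran-4-ol
Conditions: Bu4NF, THF, 0 °C → rt; Et3N-buffered SiO2
Reagents that add atoms: none
Why: Fluoride cleavage of both secondary silyl ethers runs under basic conditions that the acid-labile aryl enol ether tolerates, and no stereocentre is affected.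

Step 10
Reactants: 15 (2S,4S)-6-(4-benzyloxy-3-methoxyphenyl)-2-[(1R)-2-(4-benzyloxyphenyl)-1-hydroxyethyl]-3,4-dihydro-2H-pyran-4-ol
Product: 16 (2S,4R,6S)-2-(4-benzyloxy-3-methoxyphenyl)-6-[(1R)-2-(4-benzyloxyphenyl)-1-hydroxyethyl]oxan-4-ol
Conditions: H2 (1 atm), [Ir(cod)(PCy3)(py)]PF6 (5 mol%), CH2Cl2, 0 °C → rt
Reagents that add atoms: none
Why: Hydroxyl-directed homogeneous hydrogenation, in which the cationic iridium centre binds the allylic C3 hydroxyl (and the C6 hydroxyl on the same face) and delivers both hydrogens to that face of C1=C2, so H at C1 should end up cis to the C3 hydroxyl and the C5 side chain and the aryl group trans to both (C1 S), the isomer that surface hydrogenation or hydride reduction of an oxocarbenium ion would not give.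

Step 11
Reactants: 16 (2S,4R,6S)-2-(4-benzyloxy-3-methoxyphenyl)-6-[(1R)-2-(4-benzyloxyphenyl)-1-hydroxyethyl]oxan-4-ol
Product: 17 (2S,4R,6S)-2-(4-hydroxy-3-methoxyphenyl)-6-[(1R)-1-hydroxy-2-(4-hydroxyphenyl)ethyl]oxan-4-ol
Conditions: H2 (1 atm), 10% Pd/C, EtOAc, rt
Reagents that add atoms: none
Why: Catalytic hydrogenolysis of the two aryl benzyl ethers, which cleave much faster than the cyclic benzylic C1–O1 bond in a neutral aprotic solvent, so the ring and all four stereocentres should be retained.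

**Compound list**

1 | D-tyrosine | N[C@H](Cc1ccc(O)cc1)C(=O)O | starting material
2 | (S)-3-(4-hydroxybenzyl)oxiran-2-one (α-lactone) | O1[C@@H](Cc2ccc(O)cc2)C1=O | intermediate
3 | (R)-2-hydroxy-3-(4-hydroxyphenyl)propanoic acid | O[C@H](Cc1ccc(O)cc1)C(=O)O | intermediate
4 | benzyl (R)-3-(4-benzyloxyphenyl)-2-hydroxypropanoate | O[C@H](Cc1ccc(OCc2ccccc2)cc1)C(=O)OCc1ccccc1 | intermediate
5 | benzyl (R)-3-(4-benzyloxyphenyl)-2-(tert-butyldimethylsilyloxy)propanoate | CC(C)(C)[Si](C)(C)O[C@H](Cc1ccc(OCc2ccccc2)cc1)C(=O)OCc1ccccc1 | intermediate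
6 | (R)-3-(4-benzyloxyphenyl)-2-(tert-butyldimethylsilyloxy)propanal | CC(C)(C)[Si](C)(C)O[C@H](Cc1ccc(OCc2ccccc2)cc1)C=O | intermediate
7 | 2-(trimethylsilyloxy)buta-1,3-diene | C=CC(=C)O[Si](C)(C)C | starting material
8 | (5S,6R)-7-(4-benzyloxyphenyl)-6-(tert-butyldimethylsilyloxy)-5-hydroxyhept-1-en-3-one | C=CC(=O)C[C@H](O)[C@H](O[Si](C)(C)C(C)(C)C)Cc1ccc(OCc2ccccc2)cc1 | intermediate
9 | 4-benzyloxy-3-methoxybenzaldehyde | COc1cc(C=O)ccc1OCc1ccccc1 | starting material
10 | hemiacetal of the C5 hydroxyl of 8 with 9, present in the flask as its alkoxide on trivalent samarium (drawn as the free hemiacetal) | C=CC(=O)C[C@H](OC(O)c1ccc(OCc2ccccc2)c(OC)c1)[C@H](O[Si](C)(C)C(C)(C)C)Cc1ccc(OCc2ccccc2)cc1 | intermediate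
11 | (3S,5S,6R)-7-(4-benzyloxyphenyl)-6-(tert-butyldimethylsilyloxy)-3-hydroxyhept-1-en-5-yl 4-benzyloxy-3-methoxybenzoate | C=C[C@@H](O)C[C@H](OC(=O)c1ccc(OCc2ccccc2)c(OC)c1)[C@H](O[Si](C)(C)C(C)(C)C)Cc1ccc(OCc2ccccc2)cc1 | intermediate
12 | (3S,5S,6R)-7-(4-benzyloxyphenyl)-3,6-bis(tert-butyldimethylsilyloxy)hept-1-en-5-yl 4-benzyloxy-3-methoxybenzoate | C=C[C@@H](O[Si](C)(C)C(C)(C)C)C[C@H](OC(=O)c1ccc(OCc2ccccc2)c(OC)c1)[C@H](O[Si](C)(C)C(C)(C)C)Cc1ccc(OCc2ccccc2)cc1 | intermediate
13 | titanium alkylidene at C2 formed from 12 by alkylidene exchange (drawn as the dichlorotitanium alkylidene, TMEDA omitted) | Cl[Ti](Cl)=C[C@@H](O[Si](C)(C)C(C)(C)C)C[C@H](OC(=O)c1ccc(OCc2ccccc2)c(OC)c1)[C@H](O[Si](C)(C)C(C)(C)C)Cc1ccc(OCc2ccccc2)cc1 | intermediate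
14 | (2S,4S)-6-(4-benzyloxy-3-methoxyphenyl)-2-[(1R)-2-(4-benzyloxyphenyl)-1-(tert-butyldimethylsilyloxy)ethyl]-4-(tert-butyldimethylsilyloxy)-3,4-dihydro-2H-pyran | COc1cc(C2=C[C@@H](O[Si](C)(C)C(C)(C)C)C[C@@H]([C@H](O[Si](C)(C)C(C)(C)C)Cc3ccc(OCc4ccccc4)cc3)O2)ccc1OCc1ccccc1 | intermediate
15 | (2S,4S)-6-(4-benzyloxy-3-methoxyphenyl)-2-[(1R)-2-(4-benzyloxyphenyl)-1-hydroxyethyl]-3,4-dihydro-2H-pyran-4-ol | COc1cc(C2=C[C@@H](O)C[C@@H]([C@H](O)Cc3ccc(OCc4ccccc4)cc3)O2)ccc1OCc1ccccc1 | intermediate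
16 | (2S,4R,6S)-2-(4-benzyloxy-3-methoxyphenyl)-6-[(1R)-2-(4-benzyloxyphenyl)-1-hydroxyethyl]oxan-4-ol | COc1cc([C@@H]2C[C@@H](O)C[C@@H]([C@H](O)Cc3ccc(OCc4ccccc4)cc3)O2)ccc1OCc1ccccc1 | intermediate
17 | (2S,4R,6S)-2-(4-hydroxy-3-methoxyphenyl)-6-[(1R)-1-hydroxy-2-(4-hydroxyphenyl)ethyl]oxan-4-ol | COc1cc([C@@H]2C[C@@H](O)C[C@@H]([C@H](O)Cc3ccc(O)cc3)O2)ccc1O | target

**Step count and risks**

Total step count: 11. Longest linear sequence: 11 steps (1 to 17).

Steps most likely to fail:

Step 8. The titanium ethylidene may olefinate the hindered aryl ester without closing the ring, or the allylic C3 silyloxy group may be lost from the titanacycle. The fallback separates the two events. Setting out from 12, methylenation of the ester with Cp2TiMe2 (toluene, 70 °C, dark) should give the 1-aryl vinyl ether (3S,5S,6R)-7-(4-benzyloxyphenyl)-5-{[1-(4-benzyloxy-3-methoxyphenyl)ethenyl]oxy}-3,6-bis(tert-butyldimethylsilyloxy)hept-1-ene F1. Enol ether–olefin ring-closing metathesis of F1 with the second-generation Grubbs catalyst RuCl2(=CHPh)(PCy3)(H2IMes) (toluene, 70 °C), which tolerates allylic silyl ethers, should then expel ethylene and come back to the route at glycal 14.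

Step 10. Acidic iridium hydride species may ionise the allylic alcohol of the electron-rich aryl enol ether (loss of the C3 hydroxyl, hydration of the enol ether), or hydrogen may be delivered without hydroxyl direction and give the C1 epimer. The fallback sets C1 instead by axial attack of an aryl nucleophile on a cyclic oxocarbenium ion, using the terminal vinyl carbon of 12 as C1.

- Setting out from 12, anti-Markovnikov hydroboration with 9-BBN (THF, rt) gives the B-alkyl-9-borabicyclo[3.3.1]nonane F2, which is oxidised in the same flask with NaBO3·4H2O to the primary alcohol (3R,5S,6R)-7-(4-benzyloxyphenyl)-3,6-bis(tert-butyldimethylsilyloxy)-1-hydroxyheptan-5-yl 4-benzyloxy-3-methoxybenzoate F3.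
- Reductive removal of the aryl ester with iBu2AlH (CH2Cl2, −78 °C) gives (3R,5S,6R)-7-(4-benzyloxyphenyl)-3,6-bis(tert-butyldimethylsilyloxy)heptane-1,5-diol F4.
- Oxidative lactonisation with TEMPO and PhI(OAc)2 (CH2Cl2, rt) gives the δ-lactone 6-[(1R)-2-(4-benzyloxyphenyl)-1-(tert-butyldimethylsilyloxy)ethyl]-4-(tert-butyldimethylsilyloxy)oxan-2-one F5.
- iBu2AlH at −78 °C reduces it to the lactol F6, and PhSO2H with CaCl2 (CH2Cl2) converts F6 into the anomeric 2-(phenylsulfonyl)oxane F7.
- (4-Benzyloxy-3-methoxyphenyl)magnesium bromide F8, made from purchased 1-benzyloxy-4-bromo-2-methoxybenzene and Mg in THF, is combined with ZnBr2 and F7. The sulfone ionises, and the arylzinc species should add axially to the oxocarbenium half-chair that carries the C3 and C5 substituents pseudo-equatorially, giving the 2,6-trans oxane (2S,4R,6S)-2-(4-benzyloxy-3-methoxyphenyl)-6-[(1R)-2-(4-benzyloxyphenyl)-1-(tert-butyldimethylsilyloxy)ethyl]-4-(tert-butyldimethylsilyloxy)oxane F9.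
- Desilylation of F9 with Bu4NF (THF) comes back to the route at 16.

Step 6. The vinyl ketone may polymerise or be reduced under SmI2, hemiacetal formation with the electron-rich aldehyde may be slow, and the ester may migrate from O5 to O3. The fallback separates reduction and acylation.

- Setting out from 8, Evans–Saksena reduction with Me4NBH(OAc)3 (MeCN–AcOH, −30 °C) delivers hydride intramolecularly from the C5-bound acyloxyborohydride and should give the same 1,3-anti relationship in (3S,5S,6R)-7-(4-benzyloxyphenyl)-6-(tert-butyldimethylsilyloxy)hept-1-ene-3,5-diol F10.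
- Silylation with TBSCl and imidazole (DMF, −20 °C) should select the less hindered allylic C3 hydroxyl over the C5 hydroxyl flanked by the C6 silyloxy group, giving (3S,5S,6R)-7-(4-benzyloxyphenyl)-3,6-bis(tert-butyldimethylsilyloxy)hept-1-en-5-ol F11.
- Esterification of F11 with purchased 4-benzyloxy-3-methoxybenzoic acid (EDC·HCl, DMAP, CH2Cl2) comes back to the route at 12.

**Further compounds**

F1 | step 8 | (3S,5S,6R)-7-(4-benzyloxyphenyl)-5-{[1-(4-benzyloxy-3-methoxyphenyl)ethenyl]oxy}-3,6-bis(tert-butyldimethylsilyloxy)hept-1-ene | C=C[C@@H](O[Si](C)(C)C(C)(C)C)C[C@H](OC(=C)c1ccc(OCc2ccccc2)c(OC)c1)[C@H](O[Si](C)(C)C(C)(C)C)Cc1ccc(OCc2ccccc2)cc1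
F2 | step 10 | B-alkyl-9-borabicyclo[3.3.1]nonane from hydroboration of the vinyl group of 12 | C1CCC2CCCC1B2CC[C@@H](O[Si](C)(C)C(C)(C)C)C[C@H](OC(=O)c1ccc(OCc2ccccc2)c(OC)c1)[C@H](O[Si](C)(C)C(C)(C)C)Cc1ccc(OCc2ccccc2)cc1
F3 | step 10 | (3R,5S,6R)-7-(4-benzyloxyphenyl)-3,6-bis(tert-butyldimethylsilyloxy)-1-hydroxyheptan-5-yl 4-benzyloxy-3-methoxybenzoate | OCC[C@@H](O[Si](C)(C)C(C)(C)C)C[C@H](OC(=O)c1ccc(OCc2ccccc2)c(OC)c1)[C@H](O[Si](C)(C)C(C)(C)C)Cc1ccc(OCc2ccccc2)cc1
F4 | step 10 | (3R,5S,6R)-7-(4-benzyloxyphenyl)-3,6-bis(tert-butyldimethylsilyloxy)heptane-1,5-diol | OCC[C@@H](O[Si](C)(C)C(C)(C)C)C[C@H](O)[C@H](O[Si](C)(C)C(C)(C)C)Cc1ccc(OCc2ccccc2)cc1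
F5 | step 10 | δ-lactone 6-[(1R)-2-(4-benzyloxyphenyl)-1-(tert-butyldimethylsilyloxy)ethyl]-4-(tert-butyldimethylsilyloxy)oxan-2-one | O=C1C[C@@H](O[Si](C)(C)C(C)(C)C)C[C@@H]([C@H](O[Si](C)(C)C(C)(C)C)Cc2ccc(OCc3ccccc3)cc2)O1
F6 | step 10 | lactol 6-[(1R)-2-(4-benzyloxyphenyl)-1-(tert-butyldimethylsilyloxy)ethyl]-4-(tert-butyldimethylsilyloxy)oxan-2-ol (anomeric mixture) | OC1C[C@@H](O[Si](C)(C)C(C)(C)C)C[C@@H]([C@H](O[Si](C)(C)C(C)(C)C)Cc2ccc(OCc3ccccc3)cc2)O1
F7 | step 10 | 2-(phenylsulfonyl)oxane derived from F6 (anomeric mixture) | O=S(=O)(c1ccccc1)C1C[C@@H](O[Si](C)(C)C(C)(C)C)C[C@@H]([C@H](O[Si](C)(C)C(C)(C)C)Cc2ccc(OCc3ccccc3)cc2)O1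
F8 | step 10 | (4-benzyloxy-3-methoxyphenyl)magnesium bromide | COc1cc([Mg]Br)ccc1OCc1ccccc1
F9 | step 10 | (2S,4R,6S)-2-(4-benzyloxy-3-methoxyphenyl)-6-[(1R)-2-(4-benzyloxyphenyl)-1-(tert-butyldimethylsilyloxy)ethyl]-4-(tert-butyldimethylsilyloxy)oxane | COc1cc([C@@H]2C[C@@H](O[Si](C)(C)C(C)(C)C)C[C@@H]([C@H](O[Si](C)(C)C(C)(C)C)Cc3ccc(OCc4ccccc4)cc3)O2)ccc1OCc1ccccc1
F10 | step 6 | (3S,5S,6R)-7-(4-benzyloxyphenyl)-6-(tert-butyldimethylsilyloxy)hept-1-ene-3,5-diol | C=C[C@@H](O)C[C@H](O)[C@H](O[Si](C)(C)C(C)(C)C)Cc1ccc(OCc2ccccc2)cc1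
F11 | step 6 | (3S,5S,6R)-7-(4-benzyloxyphenyl)-3,6-bis(tert-butyldimethylsilyloxy)hept-1-en-5-ol | C=C[C@@H](O[Si](C)(C)C(C)(C)C)C[C@H](O)[C@H](O[Si](C)(C)C(C)(C)C)Cc1ccc(OCc2ccccc2)cc1
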